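A stirred solution cannot stay far below its solubility while undissolved solid lies in it, or so it seems, and yet that is what I expect here.

solid substrate 1.0 M; gas phase 130 mM (held); time 25 min

    gas phase ⇌ dissolved gas, rate k1*(csat - [dissolved gas]) (k1 = 0.817 min⁻¹, csat = 130 mM)
    starting material → side product (k2 = 0.0785 min⁻¹)
    starting material + dissolved gas → target (k3 = 0.448 L mol⁻¹ min⁻¹)
    solid substrate ⇌ starting material, rate k4*(cs4 - [starting material]) while solid is left; crystals form when [starting material] > cs4 (cs4 = 0.53 M, k4 = 0.0709 min⁻¹)
    target ⇌ isomer of the product (K5 = 0.267, k5 = 0.0263 min⁻¹)
    2 starting material → homo dimer (k6 = 0.0649 L mol⁻¹ min⁻¹)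

1. amount of target at 25 min, in percent of the solid substrate charged
2. concentration of dissolved gas in solution at 25 min, in percent of saturation

The charge of 1.0 M stands above the solubility of 0.53 M, so saturation looks certain. Let A be the concentration of starting material, and B that of dissolved gas. The solid feeds A with coefficient 0.0709 min⁻¹ times the gap to solubility. The side step and the gas together drain A with a first-order constant of 0.137 min⁻¹ at saturated gas, which is more than the dissolution coefficient. So A stops where feed equals drain, a quasi-steady state, and not at solubility.

Without the homo dimer that level is 0.181 M, and capture then holds B at 0.118 M. Adding the square term gives 0.168 M, the plateau concentration A*, the level of starting material at which dissolution just pays for its drains. That is a third of the solubility, and the contradiction is gone.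

At A*, the gas stands at 91.6% of saturation, or 0.119 M. The feed of 0.0257 M min⁻¹ would take 38.9 min to use up the charge, longer than the run. While solid lasts, target and isomer of the product together grow at zero order, at 0.00894 M min⁻¹, after a lag of 4.06 min while A climbs. That makes 18.7% of the charge. The relaxation half-life of target and isomer of the product, both ways together, is 5.55 min, short against the run, so the isomer trails its equilibrium share and by my estimate takes 2.44%. My target is 16.3%.

The forecast, on the ground that “Dissolved starting material settles within a few minutes”, gives 16.2% (14.5% to 18%) of target and 91.6% (90.5% to 92.5%) of saturation, its target slightly below mine.

The flask gives 16.0% of target and 91.6% of saturation. The reading to watch is the starting material, 16.7% of the charge at 25.0 min, with 30.7% still solid. The neighbour flask read at 10 min tests the plateau: A* with the same lag gives 5.31% for target plus isomer, and that flask holds 5.42%.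

(The numbers belong to no real substance; no experiment stands behind them.)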